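**Retrosynthetic overview**
1. The γ-lactone is closed last (O–C12, desilylation and lactonisation of a seven-membered γ-hydroxy acrylate); the cycloheptane is closed before it by a nickel-catalysed reductive diene–aldehyde cyclisation of an acyclic aldehyde that forms the ring bond C8–C9.
2. Enabling feature: the lactone carbons C13=C11(–C12) together with ring carbons C7 and C8 are read as a 2-(methoxycarbonyl)buta-1,3-diene C8=C7–C11=C13 held on C6 through C7. Its terminus C8 (the ring CH2) bonds to the C9 carbonyl carbon, hydride lands on C7, and the C11=C13 methylene is regenerated.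
3. Dienyl aldehyde ⇐ Stille coupling (C7–C11) of a C7 vinyl bromide with methyl 2-(tributylstannyl)acrylate; C5 ester by Yamaguchi acylation; C2 ketone by tether-directed hydration of a C2≡C3 alkyne.
4. C1 carbinol ⇐ Felkin–Anh alkynylation of a C1 ketone; C5/C6 ⇐ reagent-controlled boron syn-aldol of a Roche-derived α-silyloxy ketone with 2-bromoacrolein.
5. Chiral pool: (S)-Roche ester (C10), (R)-but-3-yn-2-ol (C4), (R)-2-methylbutanoic acid (C2′).

Key step: step 16

Locants used throughout: ring C1 [C(OH)(acyl)], C5 (CH–O-acyl), C6 (CH–O of the lactone), C7 (ring-fusion CH), C8 (CH2), C9 (CHOH), C10 (CHCH3); lactone C11 (=C13H2) and C12 (C=O); side chain C2 (C=O), C3, C4 (CHOH), C15; C2′ is the stereocentre of the 2-methylbutanoate.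

Assumption: (R)-2-methylbutanoic acid and (R)-but-3-yn-2-ol are taken as commercial in the required enantiomeric form, and (−)-Ipc2BOTf is used as a reagent solution made beforehand from (+)-α-pinene by the standard procedure.

**Route**

Step 1
Reactants: 1 methyl (S)-3-hydroxy-2-methylpropanoate
Product: 2 methyl (S)-3-[(tert-butyldimethylsilyl)oxy]-2-methylpropanoate
Conditions: TBSCl, imidazole, CH2Cl2, 0 °C → rt
Reagents that add atoms: tert-butyldimethylsilyl chloride, CC(C)(C)[Si](C)(C)Cl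
Why: Routine silyl ether formation on the primary alcohol; C10 comes from the chiral pool and is not touched.

Step 2
Reactants: 2 methyl (S)-3-[(tert-butyldimethylsilyl)oxy]-2-methylpropanoate
Product: 4 (S)-4-[(tert-butyldimethylsilyl)oxy]-3-methylbutan-2-one, via Weinreb amide 3 (not isolated)
Conditions: MeNH(OMe)·HCl, i-PrMgCl, THF, −20 °C; then MeMgBr, 0 °C
Reagents that add atoms: methylmagnesium bromide, C[Mg]Br
Why: One-pot Weinreb ketone synthesis: the chloromagnesium amide converts the ester into amide 3, whose chelated tetrahedral adduct with MeMgBr releases the ketone only on work-up, so neither over-addition nor epimerisation at C10 is expected.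

Step 3
Reactants: 4 (S)-4-[(tert-butyldimethylsilyl)oxy]-3-methylbutan-2-one
Product: 6 (S)-4-[(tert-butyldimethylsilyl)oxy]-3-methyl-1-[(triethylsilyl)oxy]butan-2-one, via triethylsilyl enol ether 5 (not isolated)
Conditions: LDA, THF, −78 °C; TESCl; then mCPBA, NaHCO3, CH2Cl2, −20 → 0 °C
Reagents that add atoms: chlorotriethylsilane, CC[Si](CC)(CC)Cl; 3-chloroperbenzoic acid, OOC(=O)c1cccc(Cl)c1
Why: Rubottom oxidation: kinetic deprotonation at the methyl group gives the less substituted silyl enol ether, and epoxidation with 1,4-silyl shift gives the α-silyloxy ketone without enolising C10.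

Step 4
Reactants: 7 acrolein
Product: 9 2-bromoprop-2-enal, via 2,3-dibromopropanal 8 (not isolated)
Conditions: Br2, CH2Cl2, −78 °C; then Et3N, −78 → 0 °C
Reagents that add atoms: bromine, BrBr
Why: Bromine addition to the enal followed by E1cB loss of HBr is the standard route to the α-bromoenal, which is used as a freshly prepared solution.

Step 5
Reactants: 6 (S)-4-[(tert-butyldimethylsilyl)oxy]-3-methyl-1-[(triethylsilyl)oxy]butan-2-one and 9 2-bromoprop-2-enal
Product: 11 (2S,4S,5S)-6-bromo-1-[(tert-butyldimethylsilyl)oxy]-5-hydroxy-2-methyl-4-[(triethylsilyl)oxy]hept-6-en-3-one, via Z-boron enolate 10 (not isolated)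
Conditions: (−)-Ipc2BOTf, i-Pr2NEt, CH2Cl2, −78 °C; then 9, −78 → −20 °C; H2O2, MeOH, pH 7 buffer, 0 °C
Reagents that add atoms: none
Why: Reagent-controlled boron aldol reaction: enolisation on the CH2OTES side gives the Z-enolate, whose closed chair (Zimmerman–Traxler) transition state fixes the 5,6-syn relationship, while the (−)-Ipc ligands should direct attack to the si face of the aldehyde (assigned by analogy with the sense of the corresponding Ipc2B allyl and crotyl reagents) and so set C5 and C6 against the weak bias of C10.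

Step 6
Reactants: 11 (2S,4S,5S)-6-bromo-1-[(tert-butyldimethylsilyl)oxy]-5-hydroxy-2-methyl-4-[(triethylsilyl)oxy]hept-6-en-3-one
Product: 12 (2S,4S,5S)-6-bromo-1,5-bis[(tert-butyldimethylsilyl)oxy]-2-methyl-4-[(triethylsilyl)oxy]hept-6-en-3-one
Conditions: TBSOTf, 2,6-lutidine, CH2Cl2, −78 °C
Reagents that add atoms: tert-butyldimethylsilyl triflate, CC(C)(C)[Si](C)(C)OS(=O)(=O)C(F)(F)F
Why: Silylation of the hindered allylic alcohol with the silyl triflate at low temperature avoids retro-aldol cleavage of the β-hydroxy ketone.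

Step 7
Reactants: 13 (R)-but-3-yn-2-ol
Product: 14 (R)-tert-butyl(but-3-yn-2-yloxy)dimethylsilane
Conditions: TBSCl, imidazole, CH2Cl2, rt
Reagents that add atoms: tert-butyldimethylsilyl chloride, CC(C)(C)[Si](C)(C)Cl
Why: Routine silyl ether formation; C4 comes from the chiral pool.

Step 8
Reactants: 12 (2S,4S,5S)-6-bromo-1,5-bis[(tert-butyldimethylsilyl)oxy]-2-methyl-4-[(triethylsilyl)oxy]hept-6-en-3-one and 14 (R)-tert-butyl(but-3-yn-2-yloxy)dimethylsilane
Product: 16 (1R,4R,5S,6S,10S)-C1 alkynyl carbinol [C1–OH; C2≡C3; 5-OTES; 4,6,9-tris-OTBS; C7 vinyl bromide], via lithium acetylide 15 (not isolated)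
Conditions: 14, n-BuLi, THF, −78 °C; CeCl3; then 12, −78 → −40 °C
Reagents that add atoms: none
Why: 1,2-Addition of an alkynylcerium reagent under Felkin–Anh control: with only non-chelating silyl ethers present, both α-stereocentres (C5–OTES antiperiplanar to the nucleophile, C10 with its CH2OTBS arm anti) expose the same carbonyl face, which sets C1, and the weakly basic organocerium suppresses enolisation.

Step 9
Reactants: 16 (1R,4R,5S,6S,10S)-C1 alkynyl carbinol
Product: 17 (1R,4R,5S,6S,10S)-alkynyl 1,5-diol [C1–OH; C5–OH; 4,6,9-tris-OTBS; C7 vinyl bromide]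
Conditions: PPTS, MeOH/CH2Cl2, 0 °C → rt
Reagents that add atoms: none
Why: Chemoselective acid-catalysed methanolysis removes the triethylsilyl ether much faster than the tert-butyldimethylsilyl ethers.

Step 10
Reactants: 17 (1R,4R,5S,6S,10S)-alkynyl 1,5-diol
Product: 20 (1S,4R,5S,6S,10S)-C2 ketone diol [1,5-dihydroxy; 4,6,9-tris-OTBS; C7 vinyl bromide], via dimethylsilyl ether 18 (not isolated), via cyclic alkenylsiloxane 19 (not isolated)
Conditions: (HMe2Si)2NH, 60 °C; Pt2[(CH2=CHSiMe2)2O]3 (cat.), THF, rt; then KF, KHCO3, H2O2, THF/MeOH, rt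
Reagents that add atoms: hydrogen peroxide, OO
Why: Tether-directed alkyne hydration by intramolecular hydrosilylation and Tamao–Fleming oxidation: the C5–O–SiMe2H group adds syn and 5-exo-dig, which puts silicon on C2 only, and oxidative cleavage of the alkenyl C–Si bond gives the C2 ketone with C4 untouched.

Step 11
Reactants: 20 (1S,4R,5S,6S,10S)-C2 ketone diol and 21 (R)-2-methylbutanoic acid
Product: 23 (1S,4R,5S,6S,10S,2′R)-C5 ester [5-O-(R)-2-methylbutanoyl; 1-OH; 4,6,9-tris-OTBS; C7 vinyl bromide], via mixed anhydride 22 (not isolated)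
Conditions: 21, 2,4,6-trichlorobenzoyl chloride, Et3N, THF, rt; then 20, DMAP, toluene, rt
Reagents that add atoms: none
Why: Yamaguchi esterification: the mixed anhydride acylates the only secondary hydroxyl (C5) under DMAP catalysis, the tertiary C1–OH being inert, and the mild conditions should preserve C2′.

Step 12
Reactants: 23 (1S,4R,5S,6S,10S,2′R)-C5 ester
Product: 24 (1S,4R,5S,6S,10S,2′R)-C9 primary alcohol [9-OH; 1-OH; 4,6-bis-OTBS; C7 vinyl bromide]
Conditions: HF·pyridine, pyridine, THF, 0 °C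
Reagents that add atoms: none
Why: Selective desilylation: buffered HF·pyridine cleaves the unhindered primary silyl ether well before the two hindered secondary ones.

Step 13
Reactants: 25 methyl propiolate and 26 tributyltin hydride
Product: 27 methyl 2-(tributylstannyl)prop-2-enoate
Conditions: Pd(PPh3)4 (cat.), THF, 0 °C → rt
Reagents that add atoms: none
Why: Palladium-catalysed syn hydrostannation of an ynoate places tin on the α-carbon.

Step 14
Reactants: 24 (1S,4R,5S,6S,10S,2′R)-C9 primary alcohol and 27 methyl 2-(tributylstannyl)prop-2-enoate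
Product: 28 (1S,4R,5S,6R,10S,2′R)-diene ester alcohol [C7(=C8H2)–C11(=C13H2)–CO2Me; 9-OH; 1-OH; 4,6-bis-OTBS]
Conditions: Pd2(dba)3 (cat.), AsPh3, CuI (cat.), NMP, 45 °C
Reagents that add atoms: none
Why: Stille coupling with copper co-catalysis joins the 2-bromo-1-alkene carbon C7 to the α-stannyl acrylate carbon C11 under neutral, fluoride-free conditions that tolerate the hydroxyls and silyl ethers.

Step 15
Reactants: 28 (1S,4R,5S,6R,10S,2′R)-diene ester alcohol
Product: 29 (1S,4R,5S,6R,10R,2′R)-dienyl aldehyde [C9 aldehyde; 1-OH; 4,6-bis-OTBS]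
Conditions: Dess–Martin periodinane, NaHCO3, CH2Cl2, 0 °C
Reagents that add atoms: none
Why: Dess–Martin oxidation under buffered conditions gives the aldehyde without epimerising C10 or dehydrating the β-hydroxy aldehyde; the crude aldehyde is used at once.

Step 16
Reactants: 29 (1S,4R,5S,6R,10R,2′R)-dienyl aldehyde
Product: 30 (1S,4R,5S,6R,7S,9R,10S,2′R)-cycloheptanol acrylate [methyl 2-cycloheptylacrylate; 9-OH; 1-OH; 4,6-bis-OTBS]
Conditions: Ni(acac)2 (10 mol %), Et3B, THF, rt
Reagents that add atoms: none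
Why: Proposed new method: zerovalent nickel (from Ni(acac)2 and Et3B) binds the s-cis diene C8=C7–C11=C13 and couples its terminus C8 with the Et3B-activated aldehyde carbon C9 by oxidative cyclisation to an oxanickelacycle (allylnickel over C7–C11–C13, oxygen held by nickel and boron); ethyl transfer from boron, β-hydride elimination (ethene) and C–H reductive elimination at C7 then give the C9 carbinol, the C7–H bond and the C11=C13 methylene. The closest known reaction types are the nickel-catalysed homoallylation of aldehydes with 1,3-dienes promoted by Et3B and the nickel-promoted cyclisation of diene-aldehydes tethered through the diene terminus; a tether through the internal diene carbon C7 combined with an ester on C11 has not been shown. The seven-membered ring closes in a 7-endo mode (C7 and C8 both become ring atoms) through the five-membered oxanickelacycle that bridges C7 and C9. C9 is controlled by that bridge, which forces the carbinol oxygen and the nickel, later the C7 hydrogen, onto the same ring face; C7 is controlled by C6, because A(1,2) strain places C6–H in the diene plane next to C11 and the bulky OTBS group anti to nickel, so the C5 chain and the aldehyde reach C8 from the face that gives H-6 and H-7 cis. The step needs site selectivity (aldehyde C9 over the hindered C2 ketone, terminus C8 over C13, seven- over eight-membered ring) and hydride delivery to C7 and not C13, which the oxygen-bound metallacycle holding nickel next to C7 should secure. The lactone must stay open here, since a diene locked in the lactone ring would hold the C6–O bond in the diene plane and lead to the trans ring fusion.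

Step 17
Reactants: 30 (1S,4R,5S,6R,7S,9R,10S,2′R)-cycloheptanol acrylate
Product: 32 target lactone (1S,4R,5S,6R,7S,9R,10S,2′R), via hydroxy ester 31 (not isolated)
Conditions: HF·pyridine, THF, 0 °C → rt; then PPTS (cat.), CH2Cl2, rt
Reagents that add atoms: none
Why: Cleavage of both secondary silyl ethers frees C6–OH, which lactonises onto the cis-disposed acrylate ester (acid-catalysed transesterification) to give the cis-fused α-methylene-γ-lactone, while the trans-disposed C9–OH cannot reach the ester.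

**Compound list**
1 | methyl (S)-3-hydroxy-2-methylpropanoate ((S)-Roche ester) | OC[C@H](C)C(=O)OC | starting material
2 | methyl (S)-3-[(tert-butyldimethylsilyl)oxy]-2-methylpropanoate | CC(C)(C)[Si](C)(C)OC[C@H](C)C(=O)OC | intermediate
3 | (S)-3-[(tert-butyldimethylsilyl)oxy]-N-methoxy-N,2-dimethylpropanamide (Weinreb amide) | CC(C)(C)[Si](C)(C)OC[C@H](C)C(=O)N(C)OC | intermediate
4 | (S)-4-[(tert-butyldimethylsilyl)oxy]-3-methylbutan-2-one | CC(C)(C)[Si](C)(C)OC[C@H](C)C(C)=O | intermediate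
5 | (S)-4-[(tert-butyldimethylsilyl)oxy]-3-methyl-2-[(triethylsilyl)oxy]but-1-ene (silyl enol ether) | CC(C)(C)[Si](C)(C)OC[C@H](C)C(=C)O[Si](CC)(CC)CC | intermediate
6 | (S)-4-[(tert-butyldimethylsilyl)oxy]-3-methyl-1-[(triethylsilyl)oxy]butan-2-one | CC(C)(C)[Si](C)(C)OC[C@H](C)C(=O)CO[Si](CC)(CC)CC | intermediate
7 | acrolein (prop-2-enal) | C=CC=O | starting material
8 | 2,3-dibromopropanal (racemic) | O=CC(Br)CBr | intermediate
9 | 2-bromoprop-2-enal (2-bromoacrolein) | C=C(Br)C=O | intermediate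
10 | (Z)-enol bis[(−)-isopinocampheyl]borinate of 6 (C1=C5 enolate, O–B cis to OTES) | CC(C)(C)[Si](C)(C)OC[C@H](C)/C(OB([C@@H]1C[C@@H]2C[C@H]([C@H]1C)C2(C)C)[C@@H]1C[C@@H]2C[C@H]([C@H]1C)C2(C)C)=C/O[Si](CC)(CC)CC | intermediate
11 | (2S,4S,5S)-6-bromo-1-[(tert-butyldimethylsilyl)oxy]-5-hydroxy-2-methyl-4-[(triethylsilyl)oxy]hept-6-en-3-one (5S,6S,10S in the locants above) | CC(C)(C)[Si](C)(C)OC[C@H](C)C(=O)[C@@H](O[Si](CC)(CC)CC)[C@H](O)C(Br)=C | intermediate
12 | (2S,4S,5S)-6-bromo-1,5-bis[(tert-butyldimethylsilyl)oxy]-2-methyl-4-[(triethylsilyl)oxy]hept-6-en-3-one | CC(C)(C)[Si](C)(C)OC[C@H](C)C(=O)[C@@H](O[Si](CC)(CC)CC)[C@H](O[Si](C)(C)C(C)(C)C)C(Br)=C | intermediate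
13 | (R)-but-3-yn-2-ol | C#C[C@@H](C)O | starting material
14 | (R)-tert-butyl(but-3-yn-2-yloxy)dimethylsilane | C#C[C@@H](C)O[Si](C)(C)C(C)(C)C | intermediate
15 | lithium acetylide of 14 | [Li]C#C[C@@H](C)O[Si](C)(C)C(C)(C)C | intermediate
16 | (1R,4R,5S,6S,10S)-C1 alkynyl carbinol: TBSO–C9H2–C10H(CH3)–C1(OH)(C2≡C3–C4H(OTBS)CH3)–C5H(OTES)–C6H(OTBS)–C7(Br)=C8H2 | CC(C)(C)[Si](C)(C)OC[C@H](C)[C@@](O)(C#C[C@@H](C)O[Si](C)(C)C(C)(C)C)[C@@H](O[Si](CC)(CC)CC)[C@H](O[Si](C)(C)C(C)(C)C)C(Br)=C | intermediate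
17 | (1R,4R,5S,6S,10S)-alkynyl 1,5-diol (16 with free C5–OH) | CC(C)(C)[Si](C)(C)OC[C@H](C)[C@@](O)(C#C[C@@H](C)O[Si](C)(C)C(C)(C)C)[C@@H](O)[C@H](O[Si](C)(C)C(C)(C)C)C(Br)=C | intermediate
18 | 5-O-dimethylsilyl ether of 17 | CC(C)(C)[Si](C)(C)OC[C@H](C)[C@@](O)(C#C[C@@H](C)O[Si](C)(C)C(C)(C)C)[C@@H](O[SiH](C)C)[C@H](O[Si](C)(C)C(C)(C)C)C(Br)=C | intermediate
19 | 2,2-dimethyl-1,2-oxasilolane (ring O5–Si–C2–C1–C5) with exocyclic C2=C3H alkene, from syn 5-exo hydrosilylation | CC(C)(C)[Si](C)(C)OC[C@H](C)[C@@]1(O)/C(=C\[C@@H](C)O[Si](C)(C)C(C)(C)C)[Si](C)(C)O[C@H]1[C@H](O[Si](C)(C)C(C)(C)C)C(Br)=C | intermediate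
20 | (1S,4R,5S,6S,10S)-C2 ketone diol: C1(OH)(C2(=O)–C3H2–C4H(OTBS)CH3), C5–OH, 6,9-bis-OTBS, C7 vinyl bromide | CC(C)(C)[Si](C)(C)OC[C@H](C)[C@@](O)(C(=O)C[C@@H](C)O[Si](C)(C)C(C)(C)C)[C@@H](O)[C@H](O[Si](C)(C)C(C)(C)C)C(Br)=C | intermediate
21 | (R)-2-methylbutanoic acid | CC[C@@H](C)C(=O)O | starting material
22 | (R)-2-methylbutanoic 2,4,6-trichlorobenzoic anhydride | CC[C@@H](C)C(=O)OC(=O)c1c(Cl)cc(Cl)cc1Cl | intermediate
23 | (1S,4R,5S,6S,10S,2′R)-5-O-[(R)-2-methylbutanoyl] ester of 20 | CC(C)(C)[Si](C)(C)OC[C@H](C)[C@@](O)(C(=O)C[C@@H](C)O[Si](C)(C)C(C)(C)C)[C@@H](OC(=O)[C@H](C)CC)[C@H](O[Si](C)(C)C(C)(C)C)C(Br)=C | intermediate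
24 | (1S,4R,5S,6S,10S,2′R)-C9 primary alcohol (23 with free C9–OH) | OC[C@H](C)[C@@](O)(C(=O)C[C@@H](C)O[Si](C)(C)C(C)(C)C)[C@@H](OC(=O)[C@H](C)CC)[C@H](O[Si](C)(C)C(C)(C)C)C(Br)=C | intermediate
25 | methyl propiolate | C#CC(=O)OC | starting material
26 | tributyltin hydride | CCCC[SnH](CCCC)CCCC | starting material
27 | methyl 2-(tributylstannyl)prop-2-enoate | C=C(C(=O)OC)[Sn](CCCC)(CCCC)CCCC | intermediate
28 | (1S,4R,5S,6R,10S,2′R)-diene ester alcohol: C7(=C8H2)–C11(=C13H2)–CO2Me, C9–OH | OC[C@H](C)[C@@](O)(C(=O)C[C@@H](C)O[Si](C)(C)C(C)(C)C)[C@@H](OC(=O)[C@H](C)CC)[C@H](O[Si](C)(C)C(C)(C)C)C(=C)C(=C)C(=O)OC | intermediate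
29 | (1S,4R,5S,6R,10R,2′R)-dienyl aldehyde (28 with C9 as CHO) | O=C[C@H](C)[C@@](O)(C(=O)C[C@@H](C)O[Si](C)(C)C(C)(C)C)[C@@H](OC(=O)[C@H](C)CC)[C@H](O[Si](C)(C)C(C)(C)C)C(=C)C(=C)C(=O)OC | intermediate
30 | (1S,4R,5S,6R,7S,9R,10S,2′R)-methyl 2-cycloheptylacrylate: ring C1, C5–C10; 9-OH, 1-OH, 4,6-bis-OTBS, 5-O-acyl | COC(=O)C(=C)[C@@H]1C[C@@H](O)[C@H](C)[C@@](O)(C(=O)C[C@@H](C)O[Si](C)(C)C(C)(C)C)[C@@H](OC(=O)[C@H](C)CC)[C@@H]1O[Si](C)(C)C(C)(C)C | intermediate
31 | desilylated hydroxy ester of 30 (4,6-diol) | COC(=O)C(=C)[C@@H]1C[C@@H](O)[C@H](C)[C@@](O)(C(=O)C[C@@H](C)O)[C@@H](OC(=O)[C@H](C)CC)[C@@H]1O | intermediate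
32 | target CNP0291806.5: cis-fused α-methylene-γ-lactone (12,6-olide) on the cycloheptane; 1-OH, 9-OH, 10-CH3, C1 (R)-3-hydroxybutanoyl, 5-O-(R)-2-methylbutanoyl | C=C1C(=O)O[C@@H]2[C@H]1C[C@@H](O)[C@H](C)[C@@](O)(C(=O)C[C@@H](C)O)[C@H]2OC(=O)[C@H](C)CC | target

**Step count and risks**
Total step count: 17. Longest linear sequence: 14 steps (1, 2, 3, 5, 6, 8, 9, 10, 11, 12, 14, 15, 16, 17).

Steps most likely to fail:

1. Step 16 (proposed new method). What may go wrong: hydride delivery to C13 instead of C7, attack on the other diene face (trans ring fusion), β-elimination of the C6 silyloxy group from the allylnickel, or oligomerisation of the diene.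

2. Step 10. What may go wrong: competing hydrosilylation of the C7=C8 bromoalkene, silyl migration between O6 and O5, or oxidative cleavage of the α-hydroxy ketone in the peroxide stage. Fallback: it sets out from 12. Felkin–Anh addition of 1-ethoxyvinyllithium/CeCl3 gives the enol ether carbinol F1, which dilute oxalic acid hydrolyses to the methyl ketone F2. A reagent-controlled boron aldol reaction (the Ipc2BCl antipode that gives si-face attack, Et3N, then acetaldehyde) gives the β-hydroxy ketone F3. TBSOTf/2,6-lutidine gives the silyl ether F4, and PPTS/MeOH removes the triethylsilyl group to return to the route at 20.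

3. Step 14. What may go wrong: slow transmetalation at the hindered 2-bromo-1-alkene with protodestannylation, and Diels–Alder dimerisation of the product diene on heating. Fallback: it sets out from 24. Miyaura borylation (B2pin2, PdCl2(dppf), KOAc, dioxane) gives the alkenylboronate F5; Suzuki–Miyaura coupling with commercial methyl 2-bromoacrylate (Pd(PPh3)4, K3PO4, THF/H2O, rt) returns to the route at 28.

**Further compounds**
F1 | step 10 | C1 (1-ethoxyvinyl) carbinol from 12 | CC(C)(C)[Si](C)(C)OC[C@H](C)[C@@](O)(C(=C)OCC)[C@@H](O[Si](CC)(CC)CC)[C@H](O[Si](C)(C)C(C)(C)C)C(Br)=C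
F2 | step 10 | C1 acetyl carbinol (methyl ketone) | CC(C)(C)[Si](C)(C)OC[C@H](C)[C@@](O)(C(C)=O)[C@@H](O[Si](CC)(CC)CC)[C@H](O[Si](C)(C)C(C)(C)C)C(Br)=C
F3 | step 10 | β-hydroxy ketone (C4–OH; 5-OTES) | CC(C)(C)[Si](C)(C)OC[C@H](C)[C@@](O)(C(=O)C[C@@H](C)O)[C@@H](O[Si](CC)(CC)CC)[C@H](O[Si](C)(C)C(C)(C)C)C(Br)=C
F4 | step 10 | 4-O-TBS ether of F3 (the 5-O-triethylsilyl ether of 20) | CC(C)(C)[Si](C)(C)OC[C@H](C)[C@@](O)(C(=O)C[C@@H](C)O[Si](C)(C)C(C)(C)C)[C@@H](O[Si](CC)(CC)CC)[C@H](O[Si](C)(C)C(C)(C)C)C(Br)=C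
F5 | step 14 | C7 pinacol alkenylboronate from 24 | OC[C@H](C)[C@@](O)(C(=O)C[C@@H](C)O[Si](C)(C)C(C)(C)C)[C@@H](OC(=O)[C@H](C)CC)[C@H](O[Si](C)(C)C(C)(C)C)C(=C)B1OC(C)(C)C(C)(C)O1
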